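## Retrosynthetic overview

1. Numbering: ring A is the acyl ring (C1 carbonyl, C2 OH, C3 CHO, C4 OMe, C6 Me); ring B carries C1' CO2H, C2' OH, C3' CHO, C4' OH, C5' O-acyl, C6' Me. The plan rests on ring B, a hexasubstituted benzene with para oxygens at C2' and C5' and a third oxygen at C4' next to C5', which is a 2-alkoxyhydroquinone pattern.
2. Last disconnections: release of the C1' tert-butyl ester and the C4' benzyl ether, then the depside bond C5'–O–C(=O) between the two rings, each already formylated.
3. The C3 and C3' formyl groups come from ortho-formylation of each phenol ring on its own; ring A is bought as everninic acid.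
4. Ring B comes from a four-membered ring: a 4-alkenyl-4-silyloxy-3-benzyloxycyclobutenone opens to a dienylketene and the C2'–C1' bond closes the benzene ring (cyclobutenone first, arene second, depside last).
5. The cyclobutenone comes from benzyl semisquarate (from squaric acid) and a (Z)-3-magnesiated tert-butyl crotonate (from but-2-ynoic acid).

Key step: step 7

Remark: the enoate geometry disappears when C1' becomes aromatic, so the alkenyl unit is brought in with the carbinol carbon cis to the ester (the chelated, configurationally defined magnesium reagent). The carbinol is silylated so that it cannot close a butenolide. Both formyl groups are set before the depside bond is made, because an aryl salicylate ester would be at risk under basic formylation.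

## Route

Step 1
Reactants: 1 squaric acid; 2 benzyl alcohol (two equivalents are consumed)
Product: 3 3,4-bis(benzyloxy)cyclobut-3-ene-1,2-dione
Conditions: BnOH (2.5 equiv), toluene, reflux, Dean–Stark trap
Reagents that add atoms: benzyl alcohol (the second equivalent of 2) OCc1ccccc1
Why: Squaric acid is a strong vinylogous acid that catalyses its own twofold esterification when water is removed azeotropically (Fischer-type esterification), the usual access to dialkyl squarates, each hydroxyl taking up one molecule of benzyl alcohol.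

Step 2
Reactants: 3 3,4-bis(benzyloxy)cyclobut-3-ene-1,2-dione
Product: 5 3-(benzyloxy)cyclobut-3-ene-1,2-dione, via hydroxycyclobutenone 4 (not isolated)
Conditions: LiAlH(OtBu)3, THF, −78 to −20 °C; then 2 M HCl, CH2Cl2, rt
Reagents that add atoms: water O
Why: The hindered hydride should stop after one 1,2-reduction of a squarate carbonyl, and acid then ionizes the allylic carbinol of 4, water adds to the alkoxy-stabilized cation and benzyl alcohol is lost (carbonyl reduction followed by vinylogous-ester hydrolysis with transposition), the known way to alkyl semisquarates.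

Step 3
Reactants: 6 but-2-ynoic acid
Product: 7 (Z)-3-iodobut-2-enoic acid
Conditions: NaI, AcOH, 110 °C
Reagents that add atoms: sodium iodide [Na+].[I-]
Why: Iodide adds in conjugate fashion to the ynoic acid and protonation follows anti (hydroiodination of an electron-poor alkyne), which should place iodine cis to the carboxyl group.

Step 4
Reactants: 7 (Z)-3-iodobut-2-enoic acid
Product: 8 tert-butyl (Z)-3-iodobut-2-enoate
Conditions: tert-butyl 2,2,2-trichloroacetimidate, BF3·OEt2 (cat.), CH2Cl2/cyclohexane, rt
Reagents that add atoms: tert-butyl 2,2,2-trichloroacetimidate CC(C)(C)OC(=N)C(Cl)(Cl)Cl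
Why: Acid-catalysed O-alkylation of the carboxylic acid by the imidate (tert-butyl ester formation) should proceed without touching the vinyl iodide or its geometry.

Step 5
Reactants: 8 tert-butyl (Z)-3-iodobut-2-enoate; 5 3-(benzyloxy)cyclobut-3-ene-1,2-dione
Product: 10 tert-butyl (Z)-3-[2-(benzyloxy)-1-hydroxy-4-oxocyclobut-2-en-1-yl]but-2-enoate (racemic), via alkenylmagnesium chloride 9 (not isolated)
Conditions: iPrMgCl·LiCl, THF, −40 °C; then added to 5 in THF, −78 °C; AcOH, −78 °C
Reagents that add atoms: none
Why: Iodine–magnesium exchange on a (Z)-β-iodoenoate should give, with retention, an alkenylmagnesium held by chelation to its own ester, which adds 1,2 to the ketone-like C2 carbonyl of 5 (next to the benzyloxy carbon) rather than to the vinylogous-ester carbonyl; the carbinol centre forms as a racemate, and the tert-butyl ester with the cold acidic quench should keep the alkoxide from lactonizing.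

Step 6
Reactants: 10 tert-butyl (Z)-3-[2-(benzyloxy)-1-hydroxy-4-oxocyclobut-2-en-1-yl]but-2-enoate
Product: 11 tert-butyl (Z)-3-[2-(benzyloxy)-4-oxo-1-[(trimethylsilyl)oxy]cyclobut-2-en-1-yl]but-2-enoate (racemic)
Conditions: N-(trimethylsilyl)imidazole, CH2Cl2, 0 °C to rt
Reagents that add atoms: N-(trimethylsilyl)imidazole C[Si](C)(C)n1ccnc1
Why: Neutral silylation of the tertiary alcohol (silyl ether formation) blocks lactonization onto the cis ester and keeps the oxygen donor that the ring opening needs.

Step 7
Reactants: 11 tert-butyl (Z)-3-[2-(benzyloxy)-4-oxo-1-[(trimethylsilyl)oxy]cyclobut-2-en-1-yl]but-2-enoate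
Product: 15 tert-butyl 4-(benzyloxy)-2,5-dihydroxy-6-methylbenzoate, via dienylketene 12 (not isolated), via cyclohexadienone 13 (not isolated), via aryl silyl ether 14 (not isolated)
Conditions: degassed toluene (dilute), 110 °C, argon; then 1 M HCl, THF, rt
Reagents that add atoms: none
Why: Thermal conrotatory four-electron opening of the cyclobutenone breaks the bond between the carbonyl carbon and the silyloxy-bearing carbon to give dienylketene 12, a disrotatory six-electron electrocyclization joins the ketene carbon (C2') to the ester-bearing alkene terminus (C1') to give cyclohexadienone 13, enolization of its β-keto ester hydrogen gives arene 14, and dilute acid removes the silyl group. The closest known reaction is the Moore ring expansion of 4-alkenyl-4-hydroxy- or 4-silyloxycyclobutenones to hydroquinones. The only ring closed is ring B, by six-electron electrocyclic closure, and each of its six carbons brings its substituent from the precursor. No stereocentre remains, because the carbinol carbon becomes C5', the sp3 carbon of 13 is lost on tautomerization and the alkene geometry is erased. The step needs torquoselectivity, which the silyloxy donor should secure by rotating outward so that the alkenyl group lies beside the ketene; the ketene carbon has no inward substituent, so the ester on the inner side of the terminus should not stop the closure, and the silyl cap together with the tert-butyl ester keeps the oxygen from forming a butenolide.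

Step 8
Reactants: 15 tert-butyl 4-(benzyloxy)-2,5-dihydroxy-6-methylbenzoate
Product: 16 tert-butyl 4-(benzyloxy)-3-formyl-2,5-dihydroxy-6-methylbenzoate
Conditions: MgCl2, Et3N, paraformaldehyde, MeCN, reflux, argon; then 1 M HCl
Reagents that add atoms: paraformaldehyde (as formaldehyde) C=O
Why: The magnesium phenoxide delivers formaldehyde to its ortho carbon and a second formaldehyde oxidizes the benzylic alkoxide (magnesium-mediated ortho-formylation of the Casnati–Skattebøl type); C3' is the only free ring position and lies ortho to the C2' phenol.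

Step 9
Reactants: 17 everninic acid
Product: 18 benzyl 2-hydroxy-4-methoxy-6-methylbenzoate
Conditions: BnBr, KHCO3, DMF, rt
Reagents that add atoms: benzyl bromide BrCc1ccccc1
Why: The carboxylate is alkylated by benzyl bromide (SN2 esterification), while the hydrogen-bonded C2 phenol is not deprotonated by bicarbonate.

Step 10
Reactants: 18 benzyl 2-hydroxy-4-methoxy-6-methylbenzoate
Product: 19 benzyl 3-formyl-2-hydroxy-4-methoxy-6-methylbenzoate
Conditions: MgCl2, Et3N, paraformaldehyde, MeCN, reflux; then 1 M HCl
Reagents that add atoms: paraformaldehyde (as formaldehyde) C=O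
Why: The same magnesium-mediated ortho-formylation can only reach C3, the one free position ortho to the C2 phenol, so C5 should stay untouched.

Step 11
Reactants: 19 benzyl 3-formyl-2-hydroxy-4-methoxy-6-methylbenzoate
Product: 20 3-formyl-2-hydroxy-4-methoxy-6-methylbenzoic acid
Conditions: H2 (1 atm), 10% Pd/C, EtOAc, rt
Reagents that add atoms: none
Why: Hydrogenolysis of the benzyl ester should be much faster than reduction of the chelated, electron-rich aryl aldehyde under these mild conditions.

Step 12
Reactants: 20 3-formyl-2-hydroxy-4-methoxy-6-methylbenzoic acid; 16 tert-butyl 4-(benzyloxy)-3-formyl-2,5-dihydroxy-6-methylbenzoate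
Product: 22 tert-butyl 4-(benzyloxy)-3-formyl-5-[(3-formyl-2-hydroxy-4-methoxy-6-methylbenzoyl)oxy]-2-hydroxy-6-methylbenzoate, via mixed anhydride 21 (not isolated)
Conditions: trifluoroacetic anhydride, toluene, 0 °C to rt
Reagents that add atoms: none
Why: Trifluoroacetic anhydride turns the hindered 2,6-disubstituted acid into mixed anhydride 21, an acylium-like donor that should acylate the unchelated C5' phenol (mixed-anhydride esterification as used for depsides); the C2' phenol and the acid's own phenol are each flanked by and hydrogen-bonded to carbonyl groups, and the two equivalents of trifluoroacetic acid set free in dilute toluene should not cleave the tert-butyl ester in the time the coupling needs.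

Step 13
Reactants: 22 tert-butyl 4-(benzyloxy)-3-formyl-5-[(3-formyl-2-hydroxy-4-methoxy-6-methylbenzoyl)oxy]-2-hydroxy-6-methylbenzoate
Product: 23 tert-butyl 3-formyl-5-[(3-formyl-2-hydroxy-4-methoxy-6-methylbenzoyl)oxy]-2,4-dihydroxy-6-methylbenzoate
Conditions: H2 (1 atm), 10% Pd/C, EtOAc, rt
Reagents that add atoms: none
Why: Neutral hydrogenolysis of the aryl benzyl ether should leave the depside ester and the tert-butyl ester intact, and the chelated aldehydes are reduced more slowly than the ether is cleaved.

Step 14
Reactants: 23 tert-butyl 3-formyl-5-[(3-formyl-2-hydroxy-4-methoxy-6-methylbenzoyl)oxy]-2,4-dihydroxy-6-methylbenzoate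
Product: 24 target
Conditions: CF3CO2H, CH2Cl2, 0 °C to rt
Reagents that add atoms: none
Why: Acidolysis of the tert-butyl ester through the tert-butyl cation (loss of isobutene) frees the C1' acid, and the aryl ester of the depside is stable to acid.

## Compound list

1 | squaric acid | O=C1C(O)=C(O)C1=O | starting material
2 | benzyl alcohol | OCc1ccccc1 | starting material
3 | 3,4-bis(benzyloxy)cyclobut-3-ene-1,2-dione | O=C1C(OCc2ccccc2)=C(OCc2ccccc2)C1=O | intermediate
4 | 2,3-bis(benzyloxy)-4-hydroxycyclobut-2-en-1-one (racemic) | O=C1C(OCc2ccccc2)=C(OCc2ccccc2)C1O | intermediate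
5 | 3-(benzyloxy)cyclobut-3-ene-1,2-dione | O=C1C=C(OCc2ccccc2)C1=O | intermediate
6 | but-2-ynoic acid | CC#CC(=O)O | starting material
7 | (Z)-3-iodobut-2-enoic acid | C/C(I)=C/C(=O)O | intermediate
8 | tert-butyl (Z)-3-iodobut-2-enoate | C/C(I)=C/C(=O)OC(C)(C)C | intermediate
9 | tert-butyl (Z)-3-(chloromagnesio)but-2-enoate | C/C([Mg]Cl)=C/C(=O)OC(C)(C)C | intermediate
10 | tert-butyl (Z)-3-[2-(benzyloxy)-1-hydroxy-4-oxocyclobut-2-en-1-yl]but-2-enoate (racemic) | O=C1C=C(OCc2ccccc2)C1(O)/C(C)=C\C(=O)OC(C)(C)C | intermediate
11 | tert-butyl (Z)-3-[2-(benzyloxy)-4-oxo-1-[(trimethylsilyl)oxy]cyclobut-2-en-1-yl]but-2-enoate (racemic) | O=C1C=C(OCc2ccccc2)C1(O[Si](C)(C)C)/C(C)=C\C(=O)OC(C)(C)C | intermediate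
12 | tert-butyl (2Z,4Z)-5-(benzyloxy)-3-methyl-7-oxo-4-[(trimethylsilyl)oxy]hepta-2,4,6-trienoate (dienylketene) | O=C=C/C(OCc1ccccc1)=C(/O[Si](C)(C)C)\C(C)=C/C(=O)OC(C)(C)C | intermediate
13 | tert-butyl 4-(benzyloxy)-2-methyl-6-oxo-3-[(trimethylsilyl)oxy]cyclohexa-2,4-diene-1-carboxylate (racemic) | O=C1C=C(OCc2ccccc2)C(O[Si](C)(C)C)=C(C)C1C(=O)OC(C)(C)C | intermediate
14 | tert-butyl 4-(benzyloxy)-2-hydroxy-6-methyl-5-[(trimethylsilyl)oxy]benzoate | Cc1c(O[Si](C)(C)C)c(OCc2ccccc2)cc(O)c1C(=O)OC(C)(C)C | intermediate
15 | tert-butyl 4-(benzyloxy)-2,5-dihydroxy-6-methylbenzoate | Cc1c(O)c(OCc2ccccc2)cc(O)c1C(=O)OC(C)(C)C | intermediate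
16 | tert-butyl 4-(benzyloxy)-3-formyl-2,5-dihydroxy-6-methylbenzoate | Cc1c(O)c(OCc2ccccc2)c(C=O)c(O)c1C(=O)OC(C)(C)C | intermediate
17 | everninic acid (2-hydroxy-4-methoxy-6-methylbenzoic acid) | COc1cc(C)c(C(=O)O)c(O)c1 | starting material
18 | benzyl 2-hydroxy-4-methoxy-6-methylbenzoate | COc1cc(C)c(C(=O)OCc2ccccc2)c(O)c1 | intermediate
19 | benzyl 3-formyl-2-hydroxy-4-methoxy-6-methylbenzoate | COc1cc(C)c(C(=O)OCc2ccccc2)c(O)c1C=O | intermediate
20 | 3-formyl-2-hydroxy-4-methoxy-6-methylbenzoic acid | COc1cc(C)c(C(=O)O)c(O)c1C=O | intermediate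
21 | 3-formyl-2-hydroxy-4-methoxy-6-methylbenzoic trifluoroacetic anhydride | COc1cc(C)c(C(=O)OC(=O)C(F)(F)F)c(O)c1C=O | intermediate
22 | tert-butyl 4-(benzyloxy)-3-formyl-5-[(3-formyl-2-hydroxy-4-methoxy-6-methylbenzoyl)oxy]-2-hydroxy-6-methylbenzoate | COc1cc(C)c(C(=O)Oc2c(C)c(C(=O)OC(C)(C)C)c(O)c(C=O)c2OCc3ccccc3)c(O)c1C=O | intermediate
23 | tert-butyl 3-formyl-5-[(3-formyl-2-hydroxy-4-methoxy-6-methylbenzoyl)oxy]-2,4-dihydroxy-6-methylbenzoate | COc1cc(C)c(C(=O)Oc2c(C)c(C(=O)OC(C)(C)C)c(O)c(C=O)c2O)c(O)c1C=O | intermediate
24 | target | COc1cc(C)c(C(=O)Oc2c(C)c(C(=O)O)c(O)c(C=O)c2O)c(O)c1C=O | target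

## Step count and risks

Total step count: 14. Longest linear sequence: 9 steps (steps 1, 2, 5, 6, 7, 8, 12, 13, 14; the branch from but-2-ynoic acid through steps 3 and 4 is equally long).

Steps most likely to fail:

1. Step 7. The six-electron closure may be slowed by the ester on the inner side of the alkene terminus, so that the ketene re-closes, dimerizes or is trapped by adventitious nucleophiles; loss of the silyl group on heating would open the way to butenolide formation. The fallback sets out from 5 and makes the isomer whose ester points away from both the carbinol and the closing bond. Lithium tert-butyl propiolate (tert-butyl propiolate, LiN(iPr)2, THF, −78 °C, cold AcOH quench) should add to the same carbonyl to give tert-butyl 3-[2-(benzyloxy)-1-hydroxy-4-oxocyclobut-2-en-1-yl]prop-2-ynoate F1. Anti hydroiodination (LiI, AcOH, MeCN, rt to 40 °C) should give tert-butyl (Z)-3-[2-(benzyloxy)-1-hydroxy-4-oxocyclobut-2-en-1-yl]-3-iodoprop-2-enoate F2, with the ring trans to the ester. Stille methylation with retention (Me4Sn, Pd(PPh3)4, CuI, DMF, 40 °C) should give tert-butyl (E)-3-[2-(benzyloxy)-1-hydroxy-4-oxocyclobut-2-en-1-yl]but-2-enoate F3. F3 cannot lactonize, so it is heated with the hydroxyl free (toluene, 110 °C) and the route is rejoined at 15.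

2. Step 5. The magnesium alkoxide may lactonize onto the cis ester before the quench, the reagent may attack the vinylogous-ester carbonyl or displace benzyloxide by addition–elimination, or incomplete exchange may let isopropylmagnesium chloride add to 5. The fallback sets out from 5 and builds the alkene after the carbinol. Lithium tert-butyl propiolate (THF, −78 °C) is added and the lithium alkoxide is silylated in the same flask with Me3SiCl to give tert-butyl 3-[2-(benzyloxy)-4-oxo-1-[(trimethylsilyl)oxy]cyclobut-2-en-1-yl]prop-2-ynoate F4. Syn carbocupration with Me2CuLi (THF, −78 °C, MeOH quench at −78 °C) should place the methyl cis to the new hydrogen and so return to 11.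

3. Step 12. Acylation of the phenol between benzyloxy and methyl may be slow, so that the mixed anhydride is consumed by self-condensation or the phenol is trifluoroacetylated, and prolonged contact with the liberated acid may begin to cleave the tert-butyl ester. The fallback sets out from 19 (and uses 16) and replaces the acid-promoted coupling by a base-mediated one with a protected acid. Protection (NaH, MeOCH2Cl, DMF, 0 °C) should give benzyl 3-formyl-4-methoxy-2-(methoxymethoxy)-6-methylbenzoate F5. Hydrogenolysis (H2, 10% Pd/C, EtOAc) should give 3-formyl-4-methoxy-2-(methoxymethoxy)-6-methylbenzoic acid F6. Carbodiimide coupling with 16 (EDC·HCl, 4-(dimethylamino)pyridine, CH2Cl2) should give tert-butyl 4-(benzyloxy)-3-formyl-5-{[3-formyl-4-methoxy-2-(methoxymethoxy)-6-methylbenzoyl]oxy}-2-hydroxy-6-methylbenzoate F7. Hydrogenolysis of the benzyl ether should give tert-butyl 3-formyl-5-{[3-formyl-4-methoxy-2-(methoxymethoxy)-6-methylbenzoyl]oxy}-2,4-dihydroxy-6-methylbenzoate F8. CF3CO2H in CH2Cl2 then removes the methoxymethyl group and the tert-butyl ester together and the route is rejoined at 24.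

## Further compounds

F1 | step 7 | tert-butyl 3-[2-(benzyloxy)-1-hydroxy-4-oxocyclobut-2-en-1-yl]prop-2-ynoate (racemic) | O=C1C=C(OCc2ccccc2)C1(O)C#CC(=O)OC(C)(C)C
F2 | step 7 | tert-butyl (Z)-3-[2-(benzyloxy)-1-hydroxy-4-oxocyclobut-2-en-1-yl]-3-iodoprop-2-enoate (racemic) | O=C1C=C(OCc2ccccc2)C1(O)/C(I)=C/C(=O)OC(C)(C)C
F3 | step 7 | tert-butyl (E)-3-[2-(benzyloxy)-1-hydroxy-4-oxocyclobut-2-en-1-yl]but-2-enoate (racemic) | O=C1C=C(OCc2ccccc2)C1(O)/C(C)=C/C(=O)OC(C)(C)C
F4 | step 5 | tert-butyl 3-[2-(benzyloxy)-4-oxo-1-[(trimethylsilyl)oxy]cyclobut-2-en-1-yl]prop-2-ynoate (racemic) | O=C1C=C(OCc2ccccc2)C1(O[Si](C)(C)C)C#CC(=O)OC(C)(C)C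
F5 | step 12 | benzyl 3-formyl-4-methoxy-2-(methoxymethoxy)-6-methylbenzoate | COCOc1c(C=O)c(OC)cc(C)c1C(=O)OCc1ccccc1
F6 | step 12 | 3-formyl-4-methoxy-2-(methoxymethoxy)-6-methylbenzoic acid | COCOc1c(C=O)c(OC)cc(C)c1C(=O)O
F7 | step 12 | tert-butyl 4-(benzyloxy)-3-formyl-5-{[3-formyl-4-methoxy-2-(methoxymethoxy)-6-methylbenzoyl]oxy}-2-hydroxy-6-methylbenzoate | COCOc1c(C=O)c(OC)cc(C)c1C(=O)Oc1c(C)c(C(=O)OC(C)(C)C)c(O)c(C=O)c1OCc1ccccc1
F8 | step 12 | tert-butyl 3-formyl-5-{[3-formyl-4-methoxy-2-(methoxymethoxy)-6-methylbenzoyl]oxy}-2,4-dihydroxy-6-methylbenzoate | COCOc1c(C=O)c(OC)cc(C)c1C(=O)Oc1c(C)c(C(=O)OC(C)(C)C)c(O)c(C=O)c1O
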